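## Retrosynthetic overview

1. Target 13 ⇐ tert-butyl ester 11 (ester unmasked last) ⇐ bicyclic diene ester 9 by late allylic hydroxylation of the C17 methyl, mirroring oxidative tailoring after cyclization.
2. 9 ⇐ acyclic tetraene 7 by one enantioselective, proton-initiated cascade: C4–C5 closes ring A, then C10–C9 closes ring B, and loss of H-7 ends it. C5, C9 and C10 are all set here.
3. The C16 acetate, the C15 ester and the 13Z geometry are already present in 7; the electron-poor C13=C14 enoate cannot attack the C8 cation, so the cascade stops at the decalin.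
4. 7 ⇐ (Z)-enol triflate 6 + acetoxymethylzinc (Negishi) ⇐ β-keto ester 4 ⇐ (E,E)-farnesyl bromide 1 + tert-butyl acetoacetate 2.

Assumption: the (S)-configured binaphthol acid is taken to give the ent (5R,9R,10R) series, the mirror of the usual (R)-ligand/normal-series sense; if a first run shows the opposite, the (R)-ligand is used with no other change.

Labdane numbering (C1–C20) is used for positions. The target is ent-16-acetoxy-17-hydroxylabda-7,13-dien-15-oic acid (13Z by CIP, 5R,9S,10R).

## Route

Step 1
Reactants: 1 (2E,6E)-farnesyl bromide; 2 tert-butyl acetoacetate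
Product: 4 tert-butyl (6E,10E)-7,11,15-trimethyl-3-oxohexadeca-6,10,14-trienoate, via acetoacetate dianion 3 (not isolated)
Conditions: 2 (1.2 equiv), NaH (1.25 equiv), THF, 0 °C; n-BuLi (1.2 equiv), 0 °C; then 1, 0 °C → rt; cold 1 M HCl quench
Reagents that add atoms: none
Why: Weiler dianion γ-alkylation: the terminal carbanion of 3 is the more nucleophilic site and displaces the primary allylic bromide by direct SN2, so the C11–C12 bond forms without allylic transposition and both E alkenes are kept; no stereocentre is formed.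

Step 2
Reactants: 4 tert-butyl (6E,10E)-7,11,15-trimethyl-3-oxohexadeca-6,10,14-trienoate
Product: 6 tert-butyl (2Z,6E,10E)-7,11,15-trimethyl-3-(trifluoromethanesulfonyloxy)hexadeca-2,6,10,14-tetraenoate, via sodium enolate 5 (not isolated)
Conditions: NaH (1.2 equiv), THF, 0 °C; PhNTf2 (1.15 equiv), 0 °C → rt; cold 1 M HCl wash
Reagents that add atoms: N-phenylbis(trifluoromethanesulfonimide), O=S(=O)(N(c1ccccc1)S(=O)(=O)C(F)(F)F)C(F)(F)F
Why: Enolate O-triflation: the sodium-chelated, U-shaped β-keto ester enolate 5 is sulfonylated on oxygen to give the (Z)-enol triflate (TfO cis to the ester), which fixes the geometry of the future C13=C14 bond.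

Step 3
Reactants: 6 tert-butyl (2Z,6E,10E)-7,11,15-trimethyl-3-(trifluoromethanesulfonyloxy)hexadeca-2,6,10,14-tetraenoate
Product: 7 tert-butyl (2Z,6E,10E)-3-(acetoxymethyl)-7,11,15-trimethylhexadeca-2,6,10,14-tetraenoate
Conditions: Zn dust, BrCH2OAc, THF, 15 °C (gives AcOCH2ZnBr, 1.5 equiv); then 6, Pd(PPh3)4 (5 mol %), THF/NMP, 25–40 °C
Reagents that add atoms: bromomethyl acetate, CC(=O)OCBr (precursor); (acetoxymethyl)zinc bromide, CC(=O)OC[Zn]Br (formed from it in the flask)
Why: Negishi cross-coupling: the α-acyloxyalkylzinc bromide is made by zinc insertion into the α-bromoalkyl ester, and oxidative addition of zerovalent palladium into the vinyl C–OTf bond, transmetalation from the chelate-stabilised organozinc and reductive elimination all go with retention, so CH2OAc ends cis to the ester (2Z); C16 arrives already as its acetate and is never a free hydroxyl, which rules out butenolide formation.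

Step 4
Reactants: 7 tert-butyl (2Z,6E,10E)-3-(acetoxymethyl)-7,11,15-trimethylhexadeca-2,6,10,14-tetraenoate
Product: 9 tert-butyl (2Z)-3-(acetoxymethyl)-5-[(1R,4aR,8aR)-2,5,5,8a-tetramethyl-1,4,4a,5,6,7,8,8a-octahydronaphthalen-1-yl]pent-2-enoate, via labd-13-en-8-yl cation 8 (not isolated)
Conditions: (S)-2-(2-fluorobenzyloxy)-2'-hydroxy-1,1'-binaphthyl (2.2 equiv), SnCl4 (2.0 equiv), toluene, −78 °C, 48–72 h; pyridine, −78 °C
Reagents that add atoms: none
Why: Proposed new method: the SnCl4-bound binaphthol is a chiral Brønsted acid that protonates only the terminal isopropylidene alkene, on one enantioface; the chair–chair folded (E,E)-triene then closes ring A (C4–C5) and ring B (C10–C9) by antiperiplanar additions, which fixes the trans ring fusion and the equatorial C9 side chain relative to C5 (absolute sense from the (S)-ligand); the ester-conjugated C13=C14 alkene is too electron-poor to attack cation 8, which instead loses the axial H-7 to the stannate counter-ion to give the trisubstituted C7=C8 alkene; the closest known reaction type is the Lewis acid-assisted chiral Brønsted acid (Yamamoto-type) polyene cyclization of homofarnesyl substrates, together with acid-mediated cyclization of farnesyl esters to drim-7-enes, and what is new is the proton-loss termination in a fully functionalised C20 chain.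

Step 5
Reactants: 9 tert-butyl (2Z)-3-(acetoxymethyl)-5-[(1R,4aR,8aR)-2,5,5,8a-tetramethyl-1,4,4a,5,6,7,8,8a-octahydronaphthalen-1-yl]pent-2-enoate
Product: 11 tert-butyl (2Z)-3-(acetoxymethyl)-5-[(1S,4aR,8aR)-2-(hydroxymethyl)-5,5,8a-trimethyl-1,4,4a,5,6,7,8,8a-octahydronaphthalen-1-yl]pent-2-enoate, via allylseleninic acid 10 (not isolated)
Conditions: SeO2 (0.5 equiv), t-BuOOH (5.5 M in decane, 3 equiv), CH2Cl2, 0 → 25 °C, 24 h
Reagents that add atoms: selenium dioxide, O=[Se]=O (oxygen carrier); tert-butyl hydroperoxide, CC(C)(C)OO (terminal oxidant)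
Why: Riley–Sharpless allylic hydroxylation: SeO2 undergoes an ene reaction at the electron-rich C7=C8 alkene (selenium to C7, hydrogen from the C17 methyl at the more substituted terminus, preferred over the hindered methine H-9), and a 2,3-sigmatropic shift then returns the double bond to C7=C8 and delivers oxygen to C17; the conjugated C13=C14 alkene is inert and no stereocentre is touched (the C9 descriptor changes from R to S only through CIP priorities).

Step 6
Reactants: 11 tert-butyl (2Z)-3-(acetoxymethyl)-5-[(1S,4aR,8aR)-2-(hydroxymethyl)-5,5,8a-trimethyl-1,4,4a,5,6,7,8,8a-octahydronaphthalen-1-yl]pent-2-enoate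
Product: 13 (2Z)-3-(acetoxymethyl)-5-[(1S,4aR,8aR)-2-(hydroxymethyl)-5,5,8a-trimethyl-1,4,4a,5,6,7,8,8a-octahydronaphthalen-1-yl]pent-2-enoic acid, via bis(trimethylsilyl) derivative 12 (not isolated)
Conditions: TMSOTf (4 equiv), 2,6-lutidine (6 equiv), CH2Cl2, 0 °C, 1–2 h; then 10% aq citric acid/THF, 25 °C, 30 min
Reagents that add atoms: none
Why: Silyl triflate cleavage of a tert-butyl ester: O-silylation and loss of isobutene under lutidine buffering use neither hydroxide nor protic acid, so the primary allylic acetate, the C7=C8 alkene and the 2Z geometry survive, and the transient silyl ester and silyl ether are hydrolysed on mild aqueous work-up to give the target.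

## Compound list

1 | (2E,6E)-1-bromo-3,7,11-trimethyldodeca-2,6,10-triene ((E,E)-farnesyl bromide) | CC(C)=CCC/C(C)=C/CC/C(C)=C/CBr | starting material
2 | tert-butyl 3-oxobutanoate (tert-butyl acetoacetate) | CC(=O)CC(=O)OC(C)(C)C | starting material
3 | lithium sodium dianion of 2 (not isolated) | [Li+].[Na+].[CH2-]C(=O)[CH-]C(=O)OC(C)(C)C | intermediate
4 | tert-butyl (6E,10E)-7,11,15-trimethyl-3-oxohexadeca-6,10,14-trienoate | CC(C)=CCC/C(C)=C/CC/C(C)=C/CCC(=O)CC(=O)OC(C)(C)C | intermediate
5 | sodium (Z)-enolate of 4 (not isolated) | [Na+].CC(C)=CCC/C(C)=C/CC/C(C)=C/CC/C([O-])=C/C(=O)OC(C)(C)C | intermediate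
6 | tert-butyl (2Z,6E,10E)-7,11,15-trimethyl-3-(trifluoromethanesulfonyloxy)hexadeca-2,6,10,14-tetraenoate | CC(C)=CCC/C(C)=C/CC/C(C)=C/CC/C(OS(=O)(=O)C(F)(F)F)=C/C(=O)OC(C)(C)C | intermediate
7 | tert-butyl (2Z,6E,10E)-3-(acetoxymethyl)-7,11,15-trimethylhexadeca-2,6,10,14-tetraenoate | CC(C)=CCC/C(C)=C/CC/C(C)=C/CC/C(COC(C)=O)=C/C(=O)OC(C)(C)C | intermediate
8 | C8 tertiary cation of the bicyclic ester, tert-butyl ent-16-acetoxylabd-13-en-8-ylium-15-oate (not isolated) | CC(=O)OC/C(=C\C(=O)OC(C)(C)C)CC[C@@H]1[C+](C)CC[C@@H]2C(C)(C)CCC[C@@]12C | intermediate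
9 | tert-butyl (2Z)-3-(acetoxymethyl)-5-[(1R,4aR,8aR)-2,5,5,8a-tetramethyl-1,4,4a,5,6,7,8,8a-octahydronaphthalen-1-yl]pent-2-enoate (tert-butyl ent-16-acetoxylabda-7,13-dien-15-oate) | CC(=O)OC/C(=C\C(=O)OC(C)(C)C)CC[C@@H]1C(C)=CC[C@@H]2C(C)(C)CCC[C@@]12C | intermediate
10 | ene adduct of 9: C7 seleninic acid with exocyclic C8=C17 alkene, selenium on the ring face opposite the C10 methyl (not isolated) | CC(=O)OC/C(=C\C(=O)OC(C)(C)C)CC[C@@H]1C(=C)[C@@H]([Se](=O)O)C[C@@H]2C(C)(C)CCC[C@@]12C | intermediate
11 | tert-butyl (2Z)-3-(acetoxymethyl)-5-[(1S,4aR,8aR)-2-(hydroxymethyl)-5,5,8a-trimethyl-1,4,4a,5,6,7,8,8a-octahydronaphthalen-1-yl]pent-2-enoate | CC(=O)OC/C(=C\C(=O)OC(C)(C)C)CC[C@@H]1C(CO)=CC[C@@H]2C(C)(C)CCC[C@@]12C | intermediate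
12 | trimethylsilyl (2Z)-3-(acetoxymethyl)-5-[(1S,4aR,8aR)-5,5,8a-trimethyl-2-(trimethylsilyloxymethyl)-1,4,4a,5,6,7,8,8a-octahydronaphthalen-1-yl]pent-2-enoate (not isolated) | CC(=O)OC/C(=C\C(=O)O[Si](C)(C)C)CC[C@@H]1C(CO[Si](C)(C)C)=CC[C@@H]2C(C)(C)CCC[C@@]12C | intermediate
13 | (2Z)-3-(acetoxymethyl)-5-[(1S,4aR,8aR)-2-(hydroxymethyl)-5,5,8a-trimethyl-1,4,4a,5,6,7,8,8a-octahydronaphthalen-1-yl]pent-2-enoic acid | CC(=O)OC/C(=C\C(=O)O)CC[C@@H]1C(CO)=CC[C@@H]2C(C)(C)CCC[C@@]12C | target

## Step count and risk

Total steps: 6. Longest linear sequence: 6 (from 1 or 2 to 13).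

Step 4 is the most likely to fail. The double ring closure may stop after ring A, may end by proton loss toward C17 or C9 instead of C7, or may give only 80–90% ee. Alkene isomers would be removed on AgNO3-impregnated silica, and 9 would be brought to a single enantiomer by preparative chiral chromatography. The fallback sets out from 7 and comes back at 9, and splits the cascade into two separately controlled events. With the same chiral acid, but in CH2Cl2 and quenched after about 24 h, only ring A is closed. This gives the monocyclic triene ester tert-butyl (2Z,6E)-3-(acetoxymethyl)-7-methyl-9-[(1R)-2,6,6-trimethylcyclohex-2-en-1-yl]nona-2,6-dienoate F1 (its exocyclic alkene isomer behaves the same way), which is isolated and enriched. F1 is then re-protonated at the ring alkene with achiral SnCl4/CF3CO2H in CH2Cl2 at −78 °C. Ring B closes under control of the existing C5 stereocentre through the same chair transition state, and loss of H-7 gives 9.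

Step 5 is the second risk. The catalytic hydroxylation may be sluggish on the hindered ring alkene or may end as an alcohol/aldehyde mixture. The fallback sets out from 9 and comes back at 11, and aims for the aldehyde on purpose. 9 is oxidised with SeO2/t-BuOOH to full conversion, and the crude mixture is converged with activated MnO2 (CH2Cl2, 25 °C). This gives the single conjugated aldehyde tert-butyl (2Z)-3-(acetoxymethyl)-5-[(1S,4aR,8aR)-2-formyl-5,5,8a-trimethyl-1,4,4a,5,6,7,8,8a-octahydronaphthalen-1-yl]pent-2-enoate F2. F2 is purified and reduced 1,2-selectively by Luche reduction (NaBH4, CeCl3·7H2O, MeOH, −40 °C) to 11; the enoate ester and the acetate do not react under these conditions.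

Step 3 is the third risk. Transfer of the acetoxymethyl group from zinc to palladium may be slow, or zerovalent palladium may ionise the allylic acetate of the product. The fallback sets out from 6 and comes back at 7, and brings in C16 as carbon monoxide. Stille-type reductive carbonylation of 6 (Pd(PPh3)4, CO 1 atm, Bu3SnH added slowly, THF, 50 °C) gives, with retention, the aldehyde tert-butyl (2Z,6E,10E)-3-formyl-7,11,15-trimethylhexadeca-2,6,10,14-tetraenoate F3. Luche reduction of F3 (NaBH4, CeCl3·7H2O, MeOH, −78 °C) gives the hydroxy ester tert-butyl (2Z,6E,10E)-3-(hydroxymethyl)-7,11,15-trimethylhexadeca-2,6,10,14-tetraenoate F4. F4 is not stored; after a cold extractive work-up into CH2Cl2 the crude solution is acetylated at once (Ac2O, pyridine, DMAP, CH2Cl2, −20 °C) to 7 before the hindered tert-butyl ester can lactonise.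

## Further compounds

F1 | step 4 | tert-butyl (2Z,6E)-3-(acetoxymethyl)-7-methyl-9-[(1R)-2,6,6-trimethylcyclohex-2-en-1-yl]nona-2,6-dienoate | CC(=O)OC/C(=C\C(=O)OC(C)(C)C)CC/C=C(\C)CC[C@H]1C(C)=CCCC1(C)C
F2 | step 5 | tert-butyl (2Z)-3-(acetoxymethyl)-5-[(1S,4aR,8aR)-2-formyl-5,5,8a-trimethyl-1,4,4a,5,6,7,8,8a-octahydronaphthalen-1-yl]pent-2-enoate | CC(=O)OC/C(=C\C(=O)OC(C)(C)C)CC[C@@H]1C(C=O)=CC[C@@H]2C(C)(C)CCC[C@@]12C
F3 | step 3 | tert-butyl (2Z,6E,10E)-3-formyl-7,11,15-trimethylhexadeca-2,6,10,14-tetraenoate | CC(C)=CCC/C(C)=C/CC/C(C)=C/CC/C(C=O)=C/C(=O)OC(C)(C)C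
F4 | step 3 | tert-butyl (2Z,6E,10E)-3-(hydroxymethyl)-7,11,15-trimethylhexadeca-2,6,10,14-tetraenoate | CC(C)=CCC/C(C)=C/CC/C(C)=C/CC/C(CO)=C/C(=O)OC(C)(C)C
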